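**Assumption:** the target SMILES has no stereocentre or stereogenic double bond, and the 18-membered cyclophane is taken to be conformationally mobile (no isolable atropisomers). The molecule is therefore achiral and no stereocontrol is needed.

## Retrosynthetic overview

1. The macrocycle is opened at the quinone C–O(aryl) bond, not at a bibenzyl or by a late quinone oxidation. The key step is an intramolecular phenoxide addition–elimination on a 2-chloro-1,4-benzoquinone, triggered by fluoride desilylation, which closes the 18-membered ring with the quinone already in place.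
2. The chloroquinone comes from CAN oxidation of a 2-chloro-1,4-dimethoxyarene. The chlorine is a spectator in the cross-couplings and then the leaving group.
3. Both ArCH2CH2Ar' bridges are made directly at the sp3 oxidation level by 9-BBN hydroboration / B-alkyl Suzuki coupling of styrenes, so no Wittig/hydrogenation is needed and the benzyl ether survives.
4. The ring B–O–ring C ether comes from a Chan–Lam coupling.
5. Ring order: all four six-membered rings are purchased as arenes. The quinone is unveiled first; the only ring formed is the 18-membered macrocycle, in the penultimate step.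

## Route

**Step 1**
Reactants: 1, 2-chloro-1,4-dimethoxybenzene; 2, iodine
Product: 3, 2-chloro-3-iodo-1,4-dimethoxybenzene
Conditions: LiTMP, THF, −78 °C, 1 h; then I2 in THF, −78 °C → rt
Reagents that add atoms: iodine, II
Why: Directed ortho-metalation removes the most acidic C3–H (flanked by Cl and OMe), the ortho-chloroaryllithium is stable to benzyne formation at −78 °C, and it is trapped by electrophilic iodination.

**Step 2**
Reactants: 4, 3-hydroxybenzaldehyde; 5, triisopropylsilyl chloride
Product: 6, 3-(triisopropylsilyloxy)benzaldehyde
Conditions: TIPSCl, imidazole, DMF, rt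
Reagents that add atoms: TIPSCl, CC(C)[Si](Cl)(C(C)C)C(C)C
Why: Standard phenol silylation; TIPS is chosen because it survives aqueous-base Suzuki conditions and CAN, yet is cleaved by fluoride in the key step.

**Step 3**
Reactants: 6; 7, methyltriphenylphosphonium bromide
Product: 8, 1-ethenyl-3-(triisopropylsilyloxy)benzene (3-TIPSO-styrene)
Conditions: Ph3PCH3Br, KOtBu, THF, 0 °C → rt
Reagents that add atoms: methyltriphenylphosphonium bromide, C[P+](c1ccccc1)(c1ccccc1)c1ccccc1.[Br-]
Why: Wittig methylenation of an aryl aldehyde; the aryl TIPS ether is inert to the preformed ylide.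

**Step 4**
Reactants: 9, 2-(benzyloxy)-5-bromobenzaldehyde; 10, mCPBA
Product: 11, 2-(benzyloxy)-5-bromophenol
Conditions: mCPBA, CH2Cl2, rt; then K2CO3, MeOH, rt
Reagents that add atoms: mCPBA, OOC(=O)c1cccc(Cl)c1 (one O)
Why: Dakin-type Baeyer–Villiger oxidation, in which the ortho-alkoxy aryl group migrates to give the aryl formate, followed by methanolysis to the phenol.

**Step 5**
Reactants: 11; 12, (4-ethenylphenyl)boronic acid
Product: 13, 1-(benzyloxy)-4-bromo-2-(4-ethenylphenoxy)benzene
Conditions: Cu(OAc)2, pyridine, 4 Å MS, CH2Cl2, air, rt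
Reagents that add atoms: (4-ethenylphenyl)boronic acid, OB(O)c1ccc(C=C)cc1
Why: Chan–Lam–Evans oxidative O-arylation installs ring B with its vinyl handle in one step; with no Pd present the aryl bromide is untouched.

**Step 6**
Reactants: 8 (1.4 equiv, pre-hydroborated); 13
Product: 14, 1-(benzyloxy)-2-(4-ethenylphenoxy)-4-{2-[3-(triisopropylsilyloxy)phenyl]ethyl}benzene
Conditions: 8, 9-BBN (1.3 equiv), THF, 0 °C → rt; then 13, Pd(dppf)Cl2, aq. K3PO4, THF/DMF, 50 °C
Reagents that add atoms: none (9-BBN delivers only H)
Why: Anti-Markovnikov hydroboration then B-alkyl Suzuki–Miyaura coupling gives the C–D bibenzyl directly; keeping styrene 8 in excess over 9-BBN leaves no B–H to attack the spectator ring-B vinyl group.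

**Step 7**
Reactants: 14 (pre-hydroborated); 3
Product: 15, 2-chloro-1,4-dimethoxy-3-{2-[4-(2-(benzyloxy)-5-{2-[3-(triisopropylsilyloxy)phenyl]ethyl}phenoxy)phenyl]ethyl}benzene
Conditions: 14, 9-BBN, THF, rt; then 3, Pd(dppf)Cl2, AsPh3, aq. K3PO4, THF/DMF, 60 °C
Reagents that add atoms: none
Why: A second hydroboration / B-alkyl Suzuki–Miyaura coupling that is chemoselective for C–I over the neighbouring C–Cl with a dppf catalyst, giving the full acyclic skeleton with Cl correctly placed.

**Step 8**
Reactants: 15; 16, water
Product: 17, 2-chloro-3-{2-[4-(2-(benzyloxy)-5-{2-[3-(triisopropylsilyloxy)phenyl]ethyl}phenoxy)phenyl]ethyl}cyclohexa-2,5-diene-1,4-dione (the chloroquinone)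
Conditions: CAN (2.5 equiv), MeCN/H2O (2:1), 0 °C, 15 min
Reagents that add atoms: water, O (both quinone oxygens; the OMe groups leave as MeOH)
Why: Oxidative demethylation of the 1,4-dimethoxyarene, the most easily oxidised ring, by ceric ammonium nitrate; aryl-OTIPS, aryl-OBn and the mono-oxygenated rings tolerate brief cold exposure.

**Step 9 (key step)**
Reactants: 17
Product: 18, O-benzyl marchantinquinone (the 18-membered macrocycle, ring C phenol as benzyl ether)
Conditions: CsF (5 equiv), 18-crown-6 (cat.), dry MeCN, Ar, dark, rt; 17 added by syringe pump over 12 h to 1 mM final concentration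
Reagents that add atoms: none
Why: Proposed new method: fluoride cleaves the aryl TIPS ether to a naked caesium phenoxide, which adds to the chlorine-bearing C2 of the quinone (a vinylogous acid chloride) and expels chloride irreversibly, while oxa-Michael addition at C5/C6 is reversible in aprotic medium and funnels back to the ipso pathway; closest known reactions are intermolecular phenoxide substitution of halo-quinones (quinone SNAr) and fluoride-triggered desilylative SNAr macro-etherifications.

**Step 10**
Reactants: 18
Product: 19, marchantinquinone (target)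
Conditions: H2 (1 atm), 10% Pd/C, EtOAc, rt; filter under Ar; then Ag2O, MgSO4, Et2O/EtOAc, rt, 30 min
Reagents that add atoms: none
Why: Hydrogenolysis removes the benzyl ether while transiently reducing the quinone to its hydroquinone, and Ag2O selectively re-oxidises the hydroquinone to the quinone without touching the free ring-C phenol.

## Compound list

1 | 2-chloro-1,4-dimethoxybenzene | COc1ccc(OC)c(Cl)c1 | starting material
2 | iodine | II | starting material (reagent)
3 | 2-chloro-3-iodo-1,4-dimethoxybenzene | COc1ccc(OC)c(I)c1Cl | intermediate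
4 | 3-hydroxybenzaldehyde | O=Cc1cccc(O)c1 | starting material
5 | triisopropylsilyl chloride | CC(C)[Si](Cl)(C(C)C)C(C)C | starting material (reagent)
6 | 3-(triisopropylsilyloxy)benzaldehyde | O=Cc1cccc(O[Si](C(C)C)(C(C)C)C(C)C)c1 | intermediate
7 | methyltriphenylphosphonium bromide | C[P+](c1ccccc1)(c1ccccc1)c1ccccc1.[Br-] | starting material (reagent)
8 | 1-ethenyl-3-(triisopropylsilyloxy)benzene | C=Cc1cccc(O[Si](C(C)C)(C(C)C)C(C)C)c1 | intermediate
9 | 2-(benzyloxy)-5-bromobenzaldehyde | O=Cc1cc(Br)ccc1OCc1ccccc1 | starting material
10 | mCPBA | OOC(=O)c1cccc(Cl)c1 | starting material (reagent)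
11 | 2-(benzyloxy)-5-bromophenol | Oc1cc(Br)ccc1OCc1ccccc1 | intermediate
12 | (4-ethenylphenyl)boronic acid | OB(O)c1ccc(C=C)cc1 | starting material
13 | 1-(benzyloxy)-4-bromo-2-(4-ethenylphenoxy)benzene | C=Cc1ccc(Oc2cc(Br)ccc2OCc2ccccc2)cc1 | intermediate
14 | 1-(benzyloxy)-2-(4-ethenylphenoxy)-4-{2-[3-(triisopropylsilyloxy)phenyl]ethyl}benzene | C=Cc1ccc(Oc2cc(CCc3cccc(O[Si](C(C)C)(C(C)C)C(C)C)c3)ccc2OCc2ccccc2)cc1 | intermediate
15 | acyclic 2-chloro-1,4-dimethoxyarene (full skeleton) | COc1ccc(OC)c(CCc2ccc(Oc3cc(CCc4cccc(O[Si](C(C)C)(C(C)C)C(C)C)c4)ccc3OCc3ccccc3)cc2)c1Cl | intermediate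
16 | water | O | starting material (reagent)
17 | acyclic 2-chloro-3-alkyl-1,4-benzoquinone | O=C1C=CC(=O)C(CCc2ccc(Oc3cc(CCc4cccc(O[Si](C(C)C)(C(C)C)C(C)C)c4)ccc3OCc3ccccc3)cc2)=C1Cl | intermediate
18 | O-benzyl marchantinquinone | O=C1C=CC(=O)C2=C1CCc1ccc(cc1)Oc1cc(ccc1OCc1ccccc1)CCc1cccc(c1)O2 | intermediate
19 | marchantinquinone | O=C1C=CC(=O)C2=C1CCc1ccc(cc1)Oc1cc(ccc1O)CCc1cccc(c1)O2 | target

## Summary

Total steps: 10.
Longest linear sequence: 7 (steps 4 → 5 → 6 → 7 → 8 → 9 → 10, from compound 9).

Three steps most likely to fail:

1. **Step 9, quinone addition–elimination macrocyclisation.** Risks are oxa-Michael addition at C5/C6, oligomerisation, and base-induced quinone-methide tautomerisation of the alkylquinone. Fallback: move the ring closure to a C–C bond. Make the ring A–O–ring D ether intermolecularly (Cu-catalysed Ullmann coupling of the ring-D phenol with a 2-halo-3-iodo-1,4-dimethoxybenzene), close the 18-membered ring by intramolecular 9-BBN hydroboration / B-alkyl Suzuki coupling of the ring-B styrene onto the ring-A iodide, and oxidise to the quinone with CAN last.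

2. **Step 7, B-alkyl Suzuki at the di-ortho-substituted iodide.** Risks are slow oxidative addition/transmetalation and erosion of I-over-Cl selectivity. Fallback: trap the lithiated chloroarene from step 1 with DMF to give 2-chloro-3,6-dimethoxybenzaldehyde, join it to a ring-B benzylphosphonium salt by Wittig olefination, and reduce the stilbene with diimide (TsNHNH2, NaOAc), which spares the C–Cl bond, the benzyl ether and the silyl ether.

3. **Step 8, CAN oxidation.** Risks are competing oxidation of the electron-rich ring C or loss of TIPS. Fallback: carry ring A as a hydroquinone bis-MOM ether (2-chlorohydroquinone → bis-MOM → ortho-lithiation/iodination → same coupling), remove MOM with mild acid, and oxidise the free hydroquinone with Ag2O or air, so that no strong one-electron oxidant is needed.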